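The cyclopentenone ring (C1–C5) of the target carries the contiguous array C1(=O)–C5(OH)–C6(O), the α-ketol that arises when a six-membered 2-hydroxy-1,3-dione contracts; the route exploits this feature. Cleaving C1–C5 retrosynthetically gives (4S,6S)-6-dodecyl-6-hydroxy-4-silyloxycyclohex-2-ene-1,5-dione. In the forward sense its magnesium-chelated C6 alkoxide pushes ring carbon C1 from C6 onto the C5 carbonyl: one operation forms C1–C5, closes the five-membered ring, sets the C5 carbinol by relay from C6 and turns C6 into the side-chain ketone. The precursor comes from 1,3-dimethoxybenzene via a quinone monoketal; ketone reduction, acetylation and desilylation complete the synthesis.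

Key step: step 8

Remark: atom labels C1–C6 of the target are used for all intermediates; by CIP analysis the target is (4S,5S,6S) with the C4 and C5 hydroxyl groups trans on the ring; the cyclohexenedione of the key step is assumed to equilibrate with its C4=C5 enol and is used without chromatography.

Step 1
Reactants: 1 1,3-dimethoxybenzene; 2 1-bromododecane
Product: 4 2-dodecyl-1,3-dimethoxybenzene, via 2,6-dimethoxyphenyllithium 3 (not isolated)
Conditions: n-BuLi, THF, 0 → 23 °C; then 2, 23 → 50 °C
Reagents that add atoms: none
Why: Directed ortho-metalation places lithium at C2 between the two methoxy groups, the only doubly activated position, and the aryllithium is then alkylated by SN2 displacement on the primary bromide.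

Step 2
Reactants: 4 2-dodecyl-1,3-dimethoxybenzene
Product: 6 3-dodecyl-2,4-dimethoxybenzaldehyde, via aryl iminium dichlorophosphate 5 (not isolated)
Conditions: POCl3, DMF, 0 → 80 °C; then H2O, 23 °C
Reagents that add atoms: N,N-dimethylformamide, CN(C)C=O; water, O
Why: Vilsmeier–Haack formylation attacks the ring carbon that is ortho to one methoxy group and para to the other, the only free position activated by both, and water hydrolyses the iminium salt to the aldehyde.

Step 3
Reactants: 6 3-dodecyl-2,4-dimethoxybenzaldehyde
Product: 8 3-dodecyl-2,4-dimethoxyphenol, via 3-dodecyl-2,4-dimethoxyphenyl formate 7 (not isolated)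
Conditions: m-CPBA, CH2Cl2, 0 → 23 °C; then K2CO3 (0.1 equiv), MeOH, 23 °C
Reagents that add atoms: 3-chloroperbenzoic acid, OOC(=O)c1cccc(Cl)c1
Why: Dakin-type Baeyer–Villiger oxidation, in which the electron-rich aryl group migrates to oxygen to give the aryl formate that mild methanolysis cleaves to the phenol, so the formyl carbon is exchanged for the oxygen that becomes O4.

Step 4
Reactants: 8 3-dodecyl-2,4-dimethoxyphenol
Product: 9 3-dodecyl-2,4,4-trimethoxycyclohexa-2,5-dien-1-one
Conditions: PhI(OAc)2, MeOH, 0 °C; aqueous NaHCO3 work-up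
Reagents that add atoms: methanol, CO
Why: Oxidative dearomatisation of a para-methoxyphenol by a trivalent iodine reagent in methanol, where methanol adds at the methoxy-bearing para carbon to give the quinone monoketal with the ketal at the future C1 and the ketone at the future C4, a regiochemistry fixed by the position of the phenol.

Step 5
Reactants: 9 3-dodecyl-2,4,4-trimethoxycyclohexa-2,5-dien-1-one
Product: 10 (1S)-3-dodecyl-2,4,4-trimethoxycyclohexa-2,5-dien-1-ol
Conditions: (R)-Me-CBS [(R)-1-methyl-3,3-diphenyltetrahydro-1H,3H-pyrrolo[1,2-c][1,3,2]oxazaborole] (0.2 equiv), catecholborane, toluene, −78 °C; aqueous NaOH work-up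
Reagents that add atoms: none
Why: Corey–Bakshi–Shibata reduction, in which the oxazaborolidine binds the ketone anti to the larger methoxy-substituted vinyl arm and delivers hydride in a 1,2-sense to the face that gives the (S)-carbinol at the future C4, while catecholborane leaves the alkenes untouched and the basic work-up spares the acid-labile dienol ketal.

Step 6
Reactants: 10 (1S)-3-dodecyl-2,4,4-trimethoxycyclohexa-2,5-dien-1-ol
Product: 11 triisopropyl{[(1S)-3-dodecyl-2,4,4-trimethoxycyclohexa-2,5-dien-1-yl]oxy}silane
Conditions: chlorotriisopropylsilane, imidazole, 4-(dimethylamino)pyridine (cat.), DMF, 23 → 40 °C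
Reagents that add atoms: chlorotriisopropylsilane, CC(C)[Si](Cl)(C(C)C)C(C)C
Why: Standard silylation of a secondary alcohol with a silyl chloride and imidazole, chosen over a silyl triflate so that the ionisable quinone ketal never meets a strong Lewis acid, and installing at O4 a bulky triisopropylsilyl group that will neither chelate magnesium nor migrate to the neighbouring enol oxygen in the key step.

Step 7
Reactants: 11 triisopropyl{[(1S)-3-dodecyl-2,4,4-trimethoxycyclohexa-2,5-dien-1-yl]oxy}silane
Product: 13 (4S,6S)-6-dodecyl-6-hydroxy-4-[(triisopropylsilyl)oxy]cyclohex-2-ene-1,5-dione, via methoxy epoxide 12 (not isolated)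
Conditions: dimethyldioxirane (acetone solution), CH2Cl2, −40 → 0 °C; then aqueous oxalic acid, THF, 0 °C
Reagents that add atoms: dimethyldioxirane, CC1(C)OO1; water, O
Why: Rubottom-type epoxidation of the electron-rich tetrasubstituted enol ether by the dioxirane occurs anti to the neighbouring C4 silyloxy group and so sets C6 as S, after which aqueous acid opens the methoxy epoxide to the C5 ketone and C6 tertiary alcohol and hydrolyses the C1 dimethyl ketal, the electron-poor disubstituted alkene being far slower towards the oxidant.

Step 8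
Reactants: 13 (4S,6S)-6-dodecyl-6-hydroxy-4-[(triisopropylsilyl)oxy]cyclohex-2-ene-1,5-dione
Product: 14 (4S,5S)-5-hydroxy-5-tridecanoyl-4-[(triisopropylsilyl)oxy]cyclopent-2-en-1-one
Conditions: MgBr2·OEt2 (2 equiv), Et3N (0.2 equiv), CH2Cl2, −20 → 23 °C
Reagents that add atoms: none
Why: MgBr2 binds the C6 hydroxyl and the C5 carbonyl oxygen in a five-membered chelate and the catalytic amine turns the hydroxyl into the alkoxide, whose oxygen lone pair pushes the C6–C1 bond suprafacially onto C5 (α-ketol or acyloin 1,2-acyl shift) so that C1 becomes bonded to C5 and C6 becomes the tridecanoyl carbonyl carbon. The closest known reaction is the base- or metal-ion-mediated contraction of six-membered 2-hydroxy-1,3-diones to 2-acyl-2-hydroxycyclopentenones, as in the isomerisation of humulone to isohumulone. The cyclopentenone ring C1–C5 is closed by migration of a ring carbon from one neighbour to the other through a three-centre, bicyclo[3.1.0]-like transition state, not by an exo or endo cyclisation. The new C5 stereocentre is controlled by C6: syn chelation holds O6 in the plane of the C5 carbonyl, the dodecyl chain is then pseudoaxial, and C1 can only bond to the C5 face opposite to it, which gives 5S from 6S. The step needs migration towards C5 and not towards C1, secured because C5 is the non-conjugated, α-silyloxy and thus more electrophilic ketone and because only this direction keeps the C1 enone, and it needs the C4 epimer in which the C4–O bond stands anti to the incoming C1 (polar Felkin–Anh alignment of the non-chelating silyloxy group), which places C4–O trans to C5–OH; this 4S configuration is delivered by step 7 and, if C4 equilibrates through the C4=C5 enol, the same alignment should select it again. Sub-stoichiometric amine keeps the substrate from resting as the unreactive C4-deprotonated dienolate, and the triisopropylsilyl group neither chelates magnesium nor migrates to O5.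

Step 9
Reactants: 14 (4S,5S)-5-hydroxy-5-tridecanoyl-4-[(triisopropylsilyl)oxy]cyclopent-2-en-1-one
Product: 15 (4S,5R)-5-hydroxy-5-[(1S)-1-hydroxytridecyl]-4-[(triisopropylsilyl)oxy]cyclopent-2-en-1-one
Conditions: NaBH4, MeOH/CH2Cl2 (1:1), −78 °C
Reagents that add atoms: none
Why: NaBH4 in methanol–dichloromethane at −78 °C is known to reduce saturated ketones in the presence of conjugated enones, and under these non-chelating conditions hydride adds to C6 by the polar Felkin–Anh path, anti to the C5–O bond and past the flat C1 carbonyl while the cis C4 silyloxy group shields the competing trajectories, which gives the (S)-carbinol (a hydride delivered through a C5-alkoxide chelate would give the C6 epimer).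

Step 10
Reactants: 15 (4S,5R)-5-hydroxy-5-[(1S)-1-hydroxytridecyl]-4-[(triisopropylsilyl)oxy]cyclopent-2-en-1-one
Product: 16 (1S)-1-[(1R,5S)-1-hydroxy-2-oxo-5-[(triisopropylsilyl)oxy]cyclopent-3-en-1-yl]tridecyl acetate
Conditions: Ac2O, pyridine, 4-(dimethylamino)pyridine (cat.), CH2Cl2, 0 °C
Reagents that add atoms: acetic anhydride, CC(=O)OC(C)=O
Why: Nucleophilic catalysis by 4-(dimethylamino)pyridine acetylates the secondary C6 alcohol only, since the tertiary C5 hydroxyl is too hindered and O4 is still silylated, and the weakly basic medium at 0 °C avoids retro-aldol cleavage of the C5–C6 bond.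

Step 11
Reactants: 16 (1S)-1-[(1R,5S)-1-hydroxy-2-oxo-5-[(triisopropylsilyl)oxy]cyclopent-3-en-1-yl]tridecyl acetate
Product: 17 (1S)-1-[(1S,5S)-1,5-dihydroxy-2-oxocyclopent-3-en-1-yl]tridecyl acetate
Conditions: HF·pyridine, THF, 0 → 23 °C
Reagents that add atoms: none
Why: Fluoride-induced cleavage of the silyl ether under buffered acidic conditions, which leaves the acetate, the enone and the tertiary alcohol untouched and avoids the acetyl migration from O6 to O4 that a basic fluoride source could cause.

Compound list
1 | 1,3-dimethoxybenzene | COc1cccc(OC)c1 | starting material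
2 | 1-bromododecane | CCCCCCCCCCCCBr | starting material
3 | 2,6-dimethoxyphenyllithium | [Li]c1c(OC)cccc1OC | intermediate
4 | 2-dodecyl-1,3-dimethoxybenzene | CCCCCCCCCCCCc1c(OC)cccc1OC | intermediate
5 | N-[(3-dodecyl-2,4-dimethoxyphenyl)methylidene]-N-methylmethanaminium dichlorophosphate | CCCCCCCCCCCCc1c(OC)ccc(C=[N+](C)C)c1OC.[O-]P(=O)(Cl)Cl | intermediate
6 | 3-dodecyl-2,4-dimethoxybenzaldehyde | CCCCCCCCCCCCc1c(OC)ccc(C=O)c1OC | intermediate
7 | 3-dodecyl-2,4-dimethoxyphenyl formate | CCCCCCCCCCCCc1c(OC)ccc(OC=O)c1OC | intermediate
8 | 3-dodecyl-2,4-dimethoxyphenol | CCCCCCCCCCCCc1c(OC)ccc(O)c1OC | intermediate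
9 | 3-dodecyl-2,4,4-trimethoxycyclohexa-2,5-dien-1-one | CCCCCCCCCCCCC1=C(OC)C(=O)C=CC1(OC)OC | intermediate
10 | (1S)-3-dodecyl-2,4,4-trimethoxycyclohexa-2,5-dien-1-ol | CCCCCCCCCCCCC1=C(OC)[C@@H](O)C=CC1(OC)OC | intermediate
11 | triisopropyl{[(1S)-3-dodecyl-2,4,4-trimethoxycyclohexa-2,5-dien-1-yl]oxy}silane | CCCCCCCCCCCCC1=C(OC)[C@@H](O[Si](C(C)C)(C(C)C)C(C)C)C=CC1(OC)OC | intermediate
12 | (1S,5S,6R)-1-dodecyl-2,2,6-trimethoxy-5-[(triisopropylsilyl)oxy]-7-oxabicyclo[4.1.0]hept-3-ene (epoxide oxygen anti to the silyloxy group) | CCCCCCCCCCCC[C@@]12O[C@]1(OC)[C@@H](O[Si](C(C)C)(C(C)C)C(C)C)C=CC2(OC)OC | intermediate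
13 | (4S,6S)-6-dodecyl-6-hydroxy-4-[(triisopropylsilyl)oxy]cyclohex-2-ene-1,5-dione | CCCCCCCCCCCC[C@]1(O)C(=O)C=C[C@H](O[Si](C(C)C)(C(C)C)C(C)C)C1=O | intermediate
14 | (4S,5S)-5-hydroxy-5-tridecanoyl-4-[(triisopropylsilyl)oxy]cyclopent-2-en-1-one | CCCCCCCCCCCCC(=O)[C@]1(O)C(=O)C=C[C@@H]1O[Si](C(C)C)(C(C)C)C(C)C | intermediate
15 | (4S,5R)-5-hydroxy-5-[(1S)-1-hydroxytridecyl]-4-[(triisopropylsilyl)oxy]cyclopent-2-en-1-one | CCCCCCCCCCCC[C@H](O)[C@]1(O)C(=O)C=C[C@@H]1O[Si](C(C)C)(C(C)C)C(C)C | intermediate
16 | (1S)-1-[(1R,5S)-1-hydroxy-2-oxo-5-[(triisopropylsilyl)oxy]cyclopent-3-en-1-yl]tridecyl acetate | CCCCCCCCCCCC[C@H](OC(C)=O)[C@]1(O)C(=O)C=C[C@@H]1O[Si](C(C)C)(C(C)C)C(C)C | intermediate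
17 | (1S)-1-[(1S,5S)-1,5-dihydroxy-2-oxocyclopent-3-en-1-yl]tridecyl acetate | CCCCCCCCCCCC[C@H](OC(C)=O)[C@]1(O)C(=O)C=C[C@@H]1O | target

Total step count: 11. Longest linear sequence: 11 steps (1 to 17).

Steps most likely to fail

Step 8. The C4 centre can equilibrate through the enol, and the contraction may then run with poor facial selectivity at C4, because the epimer whose silyloxy group avoids the pseudoaxial dodecyl chain could contract faster and give the 4,5-cis isomer. The fallback sets out from 13 and comes back at 14; it corrects C4 after the ring contraction instead of setting it there. The contraction is run as before and the C4 epimer (4R,5S)-5-hydroxy-5-tridecanoyl-4-[(triisopropylsilyl)oxy]cyclopent-2-en-1-one F1 is carried on. HF·pyridine removes the silyl group to give (4R,5S)-4,5-dihydroxy-5-tridecanoylcyclopent-2-en-1-one F2. Mitsunobu inversion of the secondary allylic C4 hydroxyl with chloroacetic acid, PPh3 and diisopropyl azodicarboxylate gives (1S,5S)-5-hydroxy-4-oxo-5-tridecanoylcyclopent-2-en-1-yl chloroacetate F3. Thiourea and NaHCO3 in ethanol remove the chloroacetyl group to give (4S,5S)-4,5-dihydroxy-5-tridecanoylcyclopent-2-en-1-one F4. Chlorotriisopropylsilane and imidazole then silylate only the secondary hydroxyl and return 14.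

Step 9. Facial selectivity at the C6 carbonyl may be poor, since an internal hydrogen bond from the C5 hydroxyl can open a chelate-like pathway to the C6 epimer, and the ring enone may be over-reduced. The fallback sets out from 14 and comes back at 15; it replaces selective mono-reduction by catalyst-controlled global reduction and selective re-oxidation. Both carbonyl groups are reduced with (R)-Me-CBS (the oxazaborolidine of step 5, one equivalent) and excess catecholborane in toluene at −40 °C, which should override the substrate bias at C6. This gives 1-[(1S)-1-hydroxytridecyl]-5-[(triisopropylsilyl)oxy]cyclopent-3-ene-1,2-diol F5 as a mixture of epimers at the new ring carbinol, the other centres as in 15. MnO2 in CH2Cl2 then re-oxidises only the allylic ring alcohol and returns 15.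

Step 5. Enantioselectivity may be insufficient, because both carbonyl substituents are vinylic and differ only in the α-methoxy group. The fallback sets out from 9 and comes back at 10; it replaces asymmetric catalysis by resolution. Luche reduction (NaBH4, CeCl3·7H2O, MeOH, −78 °C) gives racemic 3-dodecyl-2,4,4-trimethoxycyclohexa-2,5-dien-1-ol F6. Kinetic resolution with Burkholderia cepacia lipase and vinyl acetate in tert-butyl methyl ether should acetylate the (R)-enantiomer, by the usual enantiopreference of lipases for secondary alcohols, to (1R)-3-dodecyl-2,4,4-trimethoxycyclohexa-2,5-dien-1-yl acetate F7. The unreacted (S)-alcohol 10 is separated on base-washed silica and rejoins the route.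

Further compounds
F1 | step 8 | (4R,5S)-5-hydroxy-5-tridecanoyl-4-[(triisopropylsilyl)oxy]cyclopent-2-en-1-one | CCCCCCCCCCCCC(=O)[C@]1(O)C(=O)C=C[C@H]1O[Si](C(C)C)(C(C)C)C(C)C
F2 | step 8 | (4R,5S)-4,5-dihydroxy-5-tridecanoylcyclopent-2-en-1-one | CCCCCCCCCCCCC(=O)[C@]1(O)C(=O)C=C[C@H]1O
F3 | step 8 | (1S,5S)-5-hydroxy-4-oxo-5-tridecanoylcyclopent-2-en-1-yl chloroacetate | CCCCCCCCCCCCC(=O)[C@]1(O)C(=O)C=C[C@@H]1OC(=O)CCl
F4 | step 8 | (4S,5S)-4,5-dihydroxy-5-tridecanoylcyclopent-2-en-1-one | CCCCCCCCCCCCC(=O)[C@]1(O)C(=O)C=C[C@@H]1O
F5 | step 9 | 1-[(1S)-1-hydroxytridecyl]-5-[(triisopropylsilyl)oxy]cyclopent-3-ene-1,2-diol (epimers at the new ring carbinol, other centres as in 15) | CCCCCCCCCCCC[C@H](O)[C@]1(O)C(O)C=C[C@@H]1O[Si](C(C)C)(C(C)C)C(C)C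
F6 | step 5 | rac-3-dodecyl-2,4,4-trimethoxycyclohexa-2,5-dien-1-ol | CCCCCCCCCCCCC1=C(OC)C(O)C=CC1(OC)OC
F7 | step 5 | (1R)-3-dodecyl-2,4,4-trimethoxycyclohexa-2,5-dien-1-yl acetate | CCCCCCCCCCCCC1=C(OC)[C@H](OC(C)=O)C=CC1(OC)OC
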